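The route rests on closing ring B at C2–C3, the enol-ether C=C of the vinylogous ester C1(=O)–C2=C3–O, read as a masked 1,3-diketone. The precursor is a single cyclohexene (ring A, from a Diels–Alder reaction of (E)-β-ocimene) carrying on C6 the geranyl group and a 5-methylhex-4-enoyl ketone, and on C5 a silyloxy group and an α-keto ester. Dieckmann condensation of the C2 methylene onto the ester carbon C3 forms ring B and, in one operation, the hydroxy-enedione that is the presumed biogenetic quinone–ocimene cycloadduct. Its C4 ketone and C3 enol oxygen then capture the C12=C13 alkene (Prins/oxa-cyclisation) to close rings C and D.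

Key step: step 10

Atom labels (core labels, not the locants of the systematic names): ring B = C1 (C=O), C2 (prenyl-bearing), C3 (O-bearing), C4 (C–OH), C5 (C–OH), C6 (geranyl-bearing); ring A = C5, C6, C7 (CH2), C8 (=CH), C9 (=C–CH3), C10 (CH); ring C = C4, C5, C10, C11 (CH2), C12 (CH); ring D = C3, C4, C12, C13 (CMe2), O.

Assumptions: compound 8 is used as the pure (E)-isomer. The sense of induction of the copper catalyst in step 5 is taken to give the C10 configuration drawn in 9; if it is opposite, the (S,S)-ligand is used.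

Step 1
Reactants: 1 diethyl L-tartrate
Product: 2 (2R,3R)-2,3-dihydroxy-N1,N4-dimethoxy-N1,N4-dimethylbutanediamide
Conditions: MeNH(OMe)·HCl, i-PrMgCl, THF, −20 °C to rt
Reagents that add atoms: N,O-dimethylhydroxylamine hydrochloride, CNOC.Cl
Why: Ester aminolysis by the chloromagnesium amide of N,O-dimethylhydroxylamine (ester-to-N-methoxy-N-methylamide exchange) should proceed readily on the α-hydroxy-activated diester, and the two carbinol centers are carried unchanged only to be cleaved in step 2.

Step 2
Reactants: 2 (2R,3R)-2,3-dihydroxy-N1,N4-dimethoxy-N1,N4-dimethylbutanediamide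
Product: 3 N-methoxy-N-methyl-2-oxoacetamide
Conditions: NaIO4 on SiO2, CH2Cl2, rt
Reagents that add atoms: none
Why: Malaprade glycol cleavage by periodate cuts the central C–C bond of the diol and should release two equivalents of the glyoxylic amide, which is used crude.

Step 3
Reactants: 4 methyl bromopyruvate
Product: 6 methyl 2-oxo-3-(triphenylphosphoranylidene)propanoate, via (3-methoxy-2,3-dioxopropyl)triphenylphosphonium bromide 5 (not isolated)
Conditions: PPh3, toluene, rt; then Na2CO3, CH2Cl2–H2O
Reagents that add atoms: triphenylphosphine, c1ccc(cc1)P(c1ccccc1)c1ccccc1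
Why: SN2 displacement of the α-bromide by PPh3 followed by deprotonation of the acidic phosphonium salt is the standard preparation of a keto-stabilized Wittig ylide.

Step 4
Reactants: 3 N-methoxy-N-methyl-2-oxoacetamide, 6 methyl 2-oxo-3-(triphenylphosphoranylidene)propanoate
Product: 7 methyl (3E)-5-[methoxy(methyl)amino]-2,5-dioxopent-3-enoate
Conditions: CH2Cl2, 0 °C to rt
Reagents that add atoms: none
Why: Wittig olefination of an aldehyde by a keto-stabilized ylide should give the (E)-alkene selectively.

Step 5
Reactants: 7 methyl (3E)-5-[methoxy(methyl)amino]-2,5-dioxopent-3-enoate, 8 (E)-β-ocimene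
Product: 9 methyl 2-{(1S,2R,6S)-6-[methoxy(methyl)carbamoyl]-3-methyl-2-(3-methylbut-2-en-1-yl)cyclohex-3-en-1-yl}-2-oxoacetate
Conditions: Cu(OTf)2 (10 mol %), (R,R)-t-Bu-box (11 mol %), 4 Å MS, CH2Cl2, −40 to −20 °C
Reagents that add atoms: none
Why: In this Diels–Alder reaction the α-keto ester, bound through both carbonyl oxygens to the chiral divalent copper bis(oxazoline) complex, is the dominant activator, so C6 (β to it) should bond to the unsubstituted diene terminus C7 and C5 to C10 (the orientation of the natural skeleton), endo to the bound keto ester, with the ligand shielding one face and so fixing C10, the only center that must persist since C5 and C6 are reset in steps 6 and 8.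

Step 6
Reactants: 9 Diels–Alder adduct (name as in step 5), 10 geranyl bromide
Product: 11 methyl 2-{(1S,2R,6R)-6-[(2E)-3,7-dimethylocta-2,6-dien-1-yl]-6-[methoxy(methyl)carbamoyl]-3-methyl-2-(3-methylbut-2-en-1-yl)cyclohex-3-en-1-yl}-2-oxoacetate
Conditions: LiN(i-Pr)2 (2.2 equiv), THF–DMPU, −78 to −30 °C; then 10 (1.0 equiv), −78 °C; AcOH
Reagents that add atoms: none
Why: In this dianion alkylation the first equivalent of base enolizes the acidic C5–H of the α-keto ester and the second forms the more reactive amide enolate at C6, which alone should be alkylated; the C10 side chain is pseudo-axial (allylic strain against the C9 methyl and the exocyclic C5 enolate), so the bromide should enter anti to it and set the C6 quaternary center, while the C5 configuration after protonation is of no consequence.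

Step 7
Reactants: 11 geranylated amide (name as in step 6), 12 5-bromo-2-methylpent-2-ene
Product: 13 methyl 2-{(1S,2R,6R)-6-[(2E)-3,7-dimethylocta-2,6-dien-1-yl]-3-methyl-2-(3-methylbut-2-en-1-yl)-6-(5-methylhex-4-enoyl)cyclohex-3-en-1-yl}-2-oxoacetate
Conditions: KN(SiMe3)2 (1.05 equiv), THF, −78 °C; then Me2C=CHCH2CH2MgBr (from 12, Mg, THF; 3 equiv), −78 to 0 °C; 1 M HCl, 0 °C
Reagents that add atoms: (4-methylpent-3-en-1-yl)magnesium bromide made from 12, CC(C)=CCC[Mg]Br
Why: This is a Weinreb ketone synthesis (Grignard addition to the N-methoxy-N-methylamide through a stable chelated tetrahedral intermediate) run after the α-keto ester has been protected in the flask as its C5 potassium enolate, which should leave the amide as the only electrophile.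

Step 8
Reactants: 13 keto ester (name as in step 7)
Product: 14 methyl 2-{(1R,2S,6R)-6-[(2E)-3,7-dimethylocta-2,6-dien-1-yl]-1-hydroxy-3-methyl-2-(3-methylbut-2-en-1-yl)-6-(5-methylhex-4-enoyl)cyclohex-3-en-1-yl}-2-oxoacetate
Conditions: KN(SiMe3)2 (1.1 equiv), THF, −78 °C; 2-(phenylsulfonyl)-3-phenyloxaziridine (1.3 equiv), −78 °C; AcOH
Reagents that add atoms: 2-(phenylsulfonyl)-3-phenyloxaziridine, O=S(=O)(N1OC1c1ccccc1)c1ccccc1
Why: In this enolate hydroxylation by an N-sulfonyloxaziridine only C5–H is acidic enough for one equivalent of base, and the oxidant should approach the planar enolate from the face opposite the C10 side chain and the C6 acyl group, placing the C5 hydroxyl cis to geranyl and to H-10.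

Step 9
Reactants: 14 tertiary α-hydroxy keto ester (name as in step 8)
Product: 15 methyl 2-{(1R,2S,6R)-6-[(2E)-3,7-dimethylocta-2,6-dien-1-yl]-3-methyl-2-(3-methylbut-2-en-1-yl)-6-(5-methylhex-4-enoyl)-1-[(triethylsilyl)oxy]cyclohex-3-en-1-yl}-2-oxoacetate
Conditions: Et3SiOTf, 2,6-lutidine, CH2Cl2, −78 to 0 °C
Reagents that add atoms: triethylsilyl trifluoromethanesulfonate, CC[Si](CC)(CC)OS(=O)(=O)C(F)(F)F
Why: Silylation of the hindered tertiary alcohol by the silyl triflate should be clean at low temperature, and the ether blocks retro-aldol cleavage of the β-hydroxy ketone and α-ketol shift in the basic key step.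

Step 10
Reactants: 15 silyloxy keto ester (name as in step 9)
Product: 16 (4aR,8S,8aR)-4a-[(2E)-3,7-dimethylocta-2,6-dien-1-yl]-2-hydroxy-7-methyl-3,8-bis(3-methylbut-2-en-1-yl)-8a-[(triethylsilyl)oxy]-4a,5,8,8a-tetrahydronaphthalene-1,4-dione
Conditions: KN(SiMe3)2 (2.2 equiv), THF, −78 to 0 °C; AcOH
Reagents that add atoms: none
Why: The base can enolize only C2 (C6 is quaternary, C5 is fully substituted and C4 has no α-hydrogen), and the potassium enolate adds to the ester carbonyl C3 of the α-keto ester; loss of methoxide gives the cyclic tricarbonyl array, which is deprotonated at once to a stabilized enolate and so drains the reversible five-membered aldol adduct at the C4 ketone. The closest known reaction type is the Dieckmann (intramolecular crossed Claisen) condensation of a ketone enolate with an oxalyl-type ester to give a cyclohexane-1,3-dione. Ring B closes in the 6-(enolendo)-exo-trig mode. No stereocenter is created, and C5, C6 and C10 are untouched because C5 and C6 carry no hydrogen and H-10 is not acidic. The selectivity needed is acylation at C3 over aldol addition at C4 and over retro-aldol or α-ketol shift of the C5 carbinol; the first is secured by the irreversible enolate formation of the product, the second by the silyl ether on the C5 oxygen.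

Step 11
Reactants: 16 ring B hydroxy-enedione (name as in step 10)
Product: 18 CNP0323114.1, via C5 triethylsilyl ether of the target 17 (not isolated)
Conditions: Me2AlCl (2.5 equiv), CH2Cl2, −78 to −20 °C; aq. NaHCO3; then HF·pyridine, THF, 0 °C to rt
Reagents that add atoms: none
Why: In this biomimetic Prins/oxa-cyclisation Me2AlCl should turn the enol into an aluminium chelate that activates the C4 ketone, the C12=C13 alkene held on the same face of ring A attacks C4 (ring C), and the tertiary C13 cation is captured by the C3 enolate oxygen (ring D); the cis fusion of ring C to ring B and of ring D to ring C fixes C4 and C12, and HF·pyridine then frees the C5 hydroxyl.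

Compound list
1 | diethyl L-tartrate, diethyl (2R,3R)-2,3-dihydroxybutanedioate | CCOC(=O)[C@H](O)[C@@H](O)C(=O)OCC | starting material
2 | (2R,3R)-2,3-dihydroxy-N1,N4-dimethoxy-N1,N4-dimethylbutanediamide | CON(C)C(=O)[C@H](O)[C@@H](O)C(=O)N(C)OC | intermediate
3 | N-methoxy-N-methyl-2-oxoacetamide | CON(C)C(=O)C=O | intermediate
4 | methyl bromopyruvate, methyl 3-bromo-2-oxopropanoate | COC(=O)C(=O)CBr | starting material
5 | (3-methoxy-2,3-dioxopropyl)triphenylphosphonium bromide | COC(=O)C(=O)C[P+](c1ccccc1)(c1ccccc1)c1ccccc1.[Br-] | intermediate (not isolated)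
6 | methyl 2-oxo-3-(triphenylphosphoranylidene)propanoate | COC(=O)C(=O)C=P(c1ccccc1)(c1ccccc1)c1ccccc1 | intermediate
7 | methyl (3E)-5-[methoxy(methyl)amino]-2,5-dioxopent-3-enoate | COC(=O)C(=O)/C=C/C(=O)N(C)OC | intermediate
8 | (E)-β-ocimene, (3E)-3,7-dimethylocta-1,3,6-triene | C=C/C(C)=C/CC=C(C)C | starting material
9 | methyl 2-{(1S,2R,6S)-6-[methoxy(methyl)carbamoyl]-3-methyl-2-(3-methylbut-2-en-1-yl)cyclohex-3-en-1-yl}-2-oxoacetate; keto ester cis to the prenyl chain, trans to the amide | CON(C)C(=O)[C@H]1CC=C(C)[C@H](CC=C(C)C)[C@@H]1C(=O)C(=O)OC | intermediate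
10 | geranyl bromide, (2E)-1-bromo-3,7-dimethylocta-2,6-diene | CC(C)=CCC/C(C)=C/CBr | starting material
11 | methyl 2-{(1S,2R,6R)-6-[(2E)-3,7-dimethylocta-2,6-dien-1-yl]-6-[methoxy(methyl)carbamoyl]-3-methyl-2-(3-methylbut-2-en-1-yl)cyclohex-3-en-1-yl}-2-oxoacetate; geranyl trans to the prenyl chain | CC(C)=CCC/C(C)=C/C[C@@]1(C(=O)N(C)OC)CC=C(C)[C@H](CC=C(C)C)[C@@H]1C(=O)C(=O)OC | intermediate
12 | 5-bromo-2-methylpent-2-ene | CC(C)=CCCBr | starting material
13 | methyl 2-{(1S,2R,6R)-6-[(2E)-3,7-dimethylocta-2,6-dien-1-yl]-3-methyl-2-(3-methylbut-2-en-1-yl)-6-(5-methylhex-4-enoyl)cyclohex-3-en-1-yl}-2-oxoacetate | CC(C)=CCC/C(C)=C/C[C@@]1(C(=O)CCC=C(C)C)CC=C(C)[C@H](CC=C(C)C)[C@@H]1C(=O)C(=O)OC | intermediate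
14 | methyl 2-{(1R,2S,6R)-6-[(2E)-3,7-dimethylocta-2,6-dien-1-yl]-1-hydroxy-3-methyl-2-(3-methylbut-2-en-1-yl)-6-(5-methylhex-4-enoyl)cyclohex-3-en-1-yl}-2-oxoacetate; OH cis to geranyl, the three carbon chains on the other face | CC(C)=CCC/C(C)=C/C[C@@]1(C(=O)CCC=C(C)C)CC=C(C)[C@H](CC=C(C)C)[C@]1(O)C(=O)C(=O)OC | intermediate
15 | methyl 2-{(1R,2S,6R)-6-[(2E)-3,7-dimethylocta-2,6-dien-1-yl]-3-methyl-2-(3-methylbut-2-en-1-yl)-6-(5-methylhex-4-enoyl)-1-[(triethylsilyl)oxy]cyclohex-3-en-1-yl}-2-oxoacetate | CC(C)=CCC/C(C)=C/C[C@@]1(C(=O)CCC=C(C)C)CC=C(C)[C@H](CC=C(C)C)[C@]1(O[Si](CC)(CC)CC)C(=O)C(=O)OC | intermediate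
16 | (4aR,8S,8aR)-4a-[(2E)-3,7-dimethylocta-2,6-dien-1-yl]-2-hydroxy-7-methyl-3,8-bis(3-methylbut-2-en-1-yl)-8a-[(triethylsilyl)oxy]-4a,5,8,8a-tetrahydronaphthalene-1,4-dione (rings A and B, cis-fused) | CC(C)=CCC/C(C)=C/C[C@@]12CC=C(C)[C@H](CC=C(C)C)[C@]1(O[Si](CC)(CC)CC)C(=O)C(O)=C(CC=C(C)C)C2=O | intermediate
17 | C5 triethylsilyl ether of the target (tetracycle, silyl on the C5 oxygen) | CC(C)=CCC/C(C)=C/C[C@]12CC=C(C)[C@@H]3C[C@@H]4C(C)(C)OC(=C(CC=C(C)C)C1=O)[C@]4(O)[C@@]32O[Si](CC)(CC)CC | intermediate (not isolated)
18 | CNP0323114.1; tetracyclic vinylogous ester with C4 (R), C5 (R), C6 (R), C10 (S), C12 (S) in the core labels, (E)-geranyl on C6, cis-diol at C4/C5 | CC(C)=CCC/C(C)=C/C[C@]12CC=C(C)[C@@H]3C[C@@H]4C(C)(C)OC(=C(CC=C(C)C)C1=O)[C@]4(O)[C@@]32O | target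

Total step count: 11. Longest linear sequence: 10 steps (steps 1, 2, 4, 5, 6, 7, 8, 9, 10, 11); step 3 is a one-step side branch.

Steps most likely to fail

Step 10. The C2 enolate may stay trapped as the five-membered aldol adduct at the C4 ketone, or silyl migration and retro-aldol opening may follow, so that acylation at C3 does not win. The fallback inverts the order of the two ring-forming events and sets out from 15. Me2AlCl (CH2Cl2, −78 °C) should make the C4 carbonyl of the α-keto ester take the C12=C13 alkene while the ester oxygen captures the C13 cation with loss of chloromethane, giving the tricyclic hydroxy lactone F5, in which C4 is a carbinol and no longer competes. Here the facial course at C4 is not enforced by ring B and rests on the cis fusion of rings C and D. Addition of the C2 potassium enolate (KN(SiMe3)2, 3 equiv, THF) to the lactone carbonyl C3 with expulsion of the tertiary alkoxide should give the ring B hydroxy enol-dione F6. Acid-catalysed cyclodehydration (PPTS, benzene, 50 °C) should then re-form ring D and rejoin the route at 17.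

Step 5. The cycloaddition may give the wrong orientation on the 1,2-disubstituted diene or poor endo and facial control, or it may divert to hetero-Diels–Alder or carbonyl-ene reaction at the bound keto group. The fallback replaces catalyst control by auxiliary control and sets out from 7. Transesterification with whichever enantiomer of 8-phenylmenthol leads to 9 (Ti(OEt)4, toluene, 80 °C) should give the 8-phenylmenthyl keto ester F1. Its SnCl4-chelated s-cis keto ester is shielded on one face by the aryl group, and cycloaddition with 8 (CH2Cl2, −78 °C) should give the adduct F2. Methanolysis (K2CO3, MeOH, 0 °C) returns to the route at 9.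

Step 6. Formation of the vicinal dianion may be incomplete because the tetrasubstituted amide enolate is hindered, and alkylation may then occur at C5 or on oxygen, or with poor facial control. The fallback replaces the dianion by a protected monoanion and sets out from 9. The more acidic C5 position is blocked as the triethylsilyl enol ether F3 (Et3SiOTf, Et3N, CH2Cl2, −78 °C). The amide enolate at C6 is then formed alone (LiN(i-Pr)2, 1.1 equiv, THF–DMPU, −78 °C) and alkylated with 10 to give the geranylated enol ether F4. Cleavage of the enol ether (HF·pyridine, THF, 0 °C) comes back to the route at 11.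

Further compounds
F1 | step 5 | 8-phenylmenthyl (3E)-5-[methoxy(methyl)amino]-2,5-dioxopent-3-enoate (the structures of F1 and F2 do not show the hand of the auxiliary) | CON(C)C(=O)/C=C/C(=O)C(=O)OC1CC(C)CCC1C(C)(C)c1ccccc1
F2 | step 5 | 8-phenylmenthyl ester analogue of 9 (same ring configuration as 9) | CON(C)C(=O)[C@H]1CC=C(C)[C@H](CC=C(C)C)[C@@H]1C(=O)C(=O)OC1CC(C)CCC1C(C)(C)c1ccccc1
F3 | step 6 | C5 triethylsilyl enol ether of 9, methyl 2-{6-[methoxy(methyl)carbamoyl]-3-methyl-2-(3-methylbut-2-en-1-yl)cyclohex-3-en-1-ylidene}-2-[(triethylsilyl)oxy]acetate (enol ether geometry as drawn, of no consequence) | CON(C)C(=O)[C@H]1CC=C(C)[C@H](CC=C(C)C)/C1=C(/O[Si](CC)(CC)CC)C(=O)OC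
F4 | step 6 | C6-geranylated silyl enol ether, the C5 triethylsilyl enol ether of 11 | CC(C)=CCC/C(C)=C/C[C@@]1(C(=O)N(C)OC)CC=C(C)[C@H](CC=C(C)C)/C1=C(/O[Si](CC)(CC)CC)C(=O)OC
F5 | step 10 | tricyclic hydroxy lactone (rings A and C, ring D as γ-lactone C3(=O)–O–C13; C4–OH, C5–OSiEt3, geranyl and 5-methylhex-4-enoyl on C6) | CC(C)=CCC/C(C)=C/C[C@@]1(C(=O)CCC=C(C)C)CC=C(C)[C@@H]2C[C@@H]3C(C)(C)OC(=O)[C@]3(O)[C@@]21O[Si](CC)(CC)CC
F6 | step 10 | ring B hydroxy enol-dione (rings A, B and C; C3 enol, C4–OH, C5–OSiEt3, free 2-hydroxypropan-2-yl on C12) | CC(C)=CCC/C(C)=C/C[C@]12CC=C(C)[C@@H]3C[C@H](C(C)(C)O)[C@](O)(C(O)=C(CC=C(C)C)C1=O)[C@@]32O[Si](CC)(CC)CC
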